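**Plan**

Cuts: the enal goes back to the methyl (E)-acrylate and its C=C bond (Wittig); the dioxane is opened at the benzylic C2–O1 bond; the carbinol C–H bond goes back to a ketone; the C3–O4 ether bond divides the molecule into 2-bromo-1-(3,4,5-trimethoxyphenyl)propan-1-one and 5-hydroxyvanillin.
Forward: both benzene rings are bought; the halves are joined through C3–O4, the acrylate is added by olefination, the ketone is reduced, and the 1,4-dioxane (the only ring made) is closed through C2–O1 before the ester is taken to the enal.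
Enabling feature: the C2(aryl)–O1/C3(methyl)–O4 stereodiad of the dioxane ring is a masked 2-aryloxy-1-arylpropan-1-one, in which C2 is a prochiral carbonyl carbon and the neighbouring C3–H is acidic, so C3 can equilibrate while C2 is reduced.
Stereochemistry: an asymmetric transfer hydrogenation with dynamic kinetic resolution turns the racemic ketone into the threo-(1S,2S) alcohol and so fixes C3 as S; ring closure through the benzylic cation then sets the aryl group trans to the C3 methyl group (2S,3S); the E-alkene comes from the stabilized ylide.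

Key step: step 7

Assumption: the reduction is taken to follow the polar Felkin–Anh course (aryloxy group anti to the hydride, methyl group beside the carbonyl oxygen), which leads to the threo alcohol, as racemic benzoin and α-alkoxy β-keto esters do with this catalyst family; the hand of the catalyst and the mode of ring closure are chosen for this outcome.

**Route**

Step 1
Reactants: 1 3,4,5-trimethoxybenzaldehyde; 2 ethylmagnesium bromide
Product: 3 rac-1-(3,4,5-trimethoxyphenyl)propan-1-ol
Conditions: EtMgBr (1.2 equiv), THF, 0 °C to rt; aq NH4Cl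
Reagents that add atoms: none
Why: Grignard addition of the ethyl group to the unhindered aromatic aldehyde should give the secondary benzylic alcohol, whose racemic stereocentre is removed in the next step.

Step 2
Reactants: 3 rac-1-(3,4,5-trimethoxyphenyl)propan-1-ol
Product: 4 1-(3,4,5-trimethoxyphenyl)propan-1-one
Conditions: activated MnO2 (excess), CH2Cl2, reflux
Reagents that add atoms: none
Why: Activated MnO2 should oxidize the electron-rich benzylic alcohol to the aryl ketone (benzylic alcohol oxidation) without touching the methyl ethers.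

Step 3
Reactants: 4 1-(3,4,5-trimethoxyphenyl)propan-1-one
Product: 5 rac-2-bromo-1-(3,4,5-trimethoxyphenyl)propan-1-one
Conditions: CuBr2 (2.1 equiv), EtOAc/CHCl3 (1:1), reflux
Reagents that add atoms: copper dibromide (CuBr2), Br[Cu]Br
Why: CuBr2 should brominate the enol of the aryl ethyl ketone at the α-carbon (α-halogenation of a ketone) while sparing the acyl-deactivated trimethoxyphenyl ring; the new stereocentre is racemic on purpose, since it is equilibrated in step 7.

Step 4
Reactants: 5 rac-2-bromo-1-(3,4,5-trimethoxyphenyl)propan-1-one; 6 3,4-dihydroxy-5-methoxybenzaldehyde (5-hydroxyvanillin)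
Product: 7 rac-3-hydroxy-5-methoxy-4-{[1-oxo-1-(3,4,5-trimethoxyphenyl)propan-2-yl]oxy}benzaldehyde
Conditions: Li2CO3 (1.1 equiv), DMF, 50 °C
Reagents that add atoms: none
Why: With one equivalent of the weak base Li2CO3 only the more acidic 4-OH (para to the formyl group) should be deprotonated, and its phenoxide displaces the activated α-bromide (regioselective Williamson ether synthesis by SN2) to form the future C3–O4 bond; the racemic product may rest partly as its six-membered hemiketal.

Step 5
Reactants: 7 rac-3-hydroxy-5-methoxy-4-{[1-oxo-1-(3,4,5-trimethoxyphenyl)propan-2-yl]oxy}benzaldehyde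
Product: 8 rac-3-(allyloxy)-5-methoxy-4-{[1-oxo-1-(3,4,5-trimethoxyphenyl)propan-2-yl]oxy}benzaldehyde
Conditions: allyl bromide (1.5 equiv), K2CO3, DMF, rt
Reagents that add atoms: allyl bromide, C=CCBr
Why: Williamson alkylation of the remaining phenoxide should cap the 3-OH as an allyl ether, draining the hemiketal equilibrium through the open form; the allyl group is chosen because it is later removed by zerovalent palladium under neutral conditions that spare the acrylate and the benzylic alcohol.

Step 6
Reactants: 8 rac-3-(allyloxy)-5-methoxy-4-{[1-oxo-1-(3,4,5-trimethoxyphenyl)propan-2-yl]oxy}benzaldehyde; 9 methyl (triphenylphosphoranylidene)acetate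
Product: 10 rac-methyl (E)-3-[3-(allyloxy)-5-methoxy-4-{[1-oxo-1-(3,4,5-trimethoxyphenyl)propan-2-yl]oxy}phenyl]acrylate
Conditions: 9 (1.2 equiv), CH2Cl2, rt
Reagents that add atoms: none
Why: The stabilized ylide should react with the aldehyde but not with the hindered aryl ketone and give the (E)-acrylate (Wittig olefination with a stabilized ylide).

Step 7
Reactants: 10 rac-methyl (E)-3-[3-(allyloxy)-5-methoxy-4-{[1-oxo-1-(3,4,5-trimethoxyphenyl)propan-2-yl]oxy}phenyl]acrylate
Product: 11 methyl (E)-3-[3-(allyloxy)-4-{[(1S,2S)-1-hydroxy-1-(3,4,5-trimethoxyphenyl)propan-2-yl]oxy}-5-methoxyphenyl]acrylate (threo)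
Conditions: RuCl[(R,R)-TsDPEN](p-cymene) (2 mol %), HCO2H/Et3N (1:2 mol/mol), DMF, 40 °C
Reagents that add atoms: none
Why: The chloride precatalyst and formate give, with loss of CO2, the 18-electron hydride RuH[(R,R)-TsDPEN](p-cymene), which hands over the hydride from Ru and a proton from N–H to the C=O group in a six-membered outer-sphere transition state, while free Et3N interconverts the two ketone enantiomers through the enol or enolate. The closest known reaction type is the Noyori–Ikariya asymmetric transfer hydrogenation with dynamic kinetic resolution of racemic α-oxygenated and α-amido aryl ketones (benzoin, α-alkoxy β-keto esters, 2-substituted cyclic aryl ketones). No ring closes in this step, only the C1–H bond of the carbinol forms. The carbinol centre is controlled by the catalyst: the CH/π contact of the η6-arene with the trimethoxyphenyl ring selects the same carbonyl face as in the reduction of acetophenone to (R)-1-phenylethanol, which reads 1S here because the oxygen-bearing alkyl group outranks the aryl group. The methyl-bearing centre is controlled by the substrate: only the (S)-ketone can offer that face with the aryloxy group anti to the incoming hydride, the methyl group beside the carbonyl oxygen and the α-hydrogen beside the aryl ring (polar Felkin–Anh arrangement, chelation being impossible at the saturated metal), so this enantiomer is drained to the threo-(1S,2S) alcohol. The step needs enantioface selectivity, threo selectivity and racemization faster than reduction of the mismatched enantiomer, which the aryl/alkyl difference at the carbonyl group, the bulk and electronegativity of the di-ortho-substituted aryloxy group and the C–H bond activated by both the aroyl and the aryloxy group secure, and the acrylate, the allyl ether and the aryl methyl ethers are inert to the catalyst.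

Step 8
Reactants: 11 methyl (E)-3-[3-(allyloxy)-4-{[(1S,2S)-1-hydroxy-1-(3,4,5-trimethoxyphenyl)propan-2-yl]oxy}-5-methoxyphenyl]acrylate
Product: 12 methyl (E)-3-[3-hydroxy-4-{[(1S,2S)-1-hydroxy-1-(3,4,5-trimethoxyphenyl)propan-2-yl]oxy}-5-methoxyphenyl]acrylate (threo)
Conditions: Pd(PPh3)4 (5 mol %), morpholine (5 equiv), THF, rt
Reagents that add atoms: none
Why: Zerovalent palladium should ionize the aryl allyl ether to a π-allyl complex that morpholine traps (Tsuji–Trost deallylation), freeing the phenol without touching the acrylate, the secondary alcohol or the two stereocentres.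

Step 9
Reactants: 12 methyl (E)-3-[3-hydroxy-4-{[(1S,2S)-1-hydroxy-1-(3,4,5-trimethoxyphenyl)propan-2-yl]oxy}-5-methoxyphenyl]acrylate
Product: 13 methyl (E)-3-[(2S,3S)-5-methoxy-3-methyl-2-(3,4,5-trimethoxyphenyl)-2,3-dihydro-1,4-benzodioxin-7-yl]acrylate (trans)
Conditions: Amberlyst 15 (H+ form), 4 Å molecular sieves, toluene, 60 °C
Reagents that add atoms: none
Why: The sulfonic acid resin should ionize the electron-rich benzylic alcohol to a 3,4,5-trimethoxybenzyl cation that the neighbouring phenol captures in a six-membered ring closure (acid-mediated SN1 cycloetherification at the C2–O1 bond), and the untouched C3 methyl centre steers the aryl group into the trans-diequatorial position under kinetic and, since the benzylic ether can re-ionize, thermodynamic control.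

Step 10
Reactants: 13 methyl (E)-3-[(2S,3S)-5-methoxy-3-methyl-2-(3,4,5-trimethoxyphenyl)-2,3-dihydro-1,4-benzodioxin-7-yl]acrylate
Product: 14 (E)-3-[(2S,3S)-5-methoxy-3-methyl-2-(3,4,5-trimethoxyphenyl)-2,3-dihydro-1,4-benzodioxin-7-yl]prop-2-en-1-ol
Conditions: i-Bu2AlH (2.5 equiv), CH2Cl2, −78 °C; aq potassium sodium tartrate
Reagents that add atoms: none
Why: i-Bu2AlH at low temperature should reduce the conjugated ester in 1,2-fashion to the allylic alcohol (ester reduction), leaving the alkene geometry, the aryl ethers and the dioxane stereocentres unchanged.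

Step 11
Reactants: 14 (E)-3-[(2S,3S)-5-methoxy-3-methyl-2-(3,4,5-trimethoxyphenyl)-2,3-dihydro-1,4-benzodioxin-7-yl]prop-2-en-1-ol
Product: 15 (E)-3-[(2S,3S)-5-methoxy-3-methyl-2-(3,4,5-trimethoxyphenyl)-2,3-dihydro-1,4-benzodioxin-7-yl]prop-2-enal (target CNP0258373.1)
Conditions: activated MnO2 (excess), CH2Cl2, rt
Reagents that add atoms: none
Why: Activated MnO2 should oxidize the cinnamyl-type allylic alcohol chemoselectively to the (E)-enal (allylic oxidation) without over-oxidation or epimerization.

**Compound list**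

1 | 3,4,5-trimethoxybenzaldehyde | COc1cc(C=O)cc(OC)c1OC | starting material
2 | ethylmagnesium bromide | CC[Mg]Br | starting material
3 | rac-1-(3,4,5-trimethoxyphenyl)propan-1-ol | CCC(O)c1cc(OC)c(OC)c(OC)c1 | intermediate
4 | 1-(3,4,5-trimethoxyphenyl)propan-1-one | CCC(=O)c1cc(OC)c(OC)c(OC)c1 | intermediate
5 | rac-2-bromo-1-(3,4,5-trimethoxyphenyl)propan-1-one | CC(Br)C(=O)c1cc(OC)c(OC)c(OC)c1 | intermediate
6 | 3,4-dihydroxy-5-methoxybenzaldehyde (5-hydroxyvanillin) | COc1cc(C=O)cc(O)c1O | starting material
7 | rac-3-hydroxy-5-methoxy-4-{[1-oxo-1-(3,4,5-trimethoxyphenyl)propan-2-yl]oxy}benzaldehyde (open form of the hemiketal pair) | COc1cc(C=O)cc(O)c1OC(C)C(=O)c1cc(OC)c(OC)c(OC)c1 | intermediate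
8 | rac-3-(allyloxy)-5-methoxy-4-{[1-oxo-1-(3,4,5-trimethoxyphenyl)propan-2-yl]oxy}benzaldehyde | COc1cc(C=O)cc(OCC=C)c1OC(C)C(=O)c1cc(OC)c(OC)c(OC)c1 | intermediate
9 | methyl (triphenylphosphoranylidene)acetate | COC(=O)C=P(c1ccccc1)(c1ccccc1)c1ccccc1 | starting material
10 | rac-methyl (E)-3-[3-(allyloxy)-5-methoxy-4-{[1-oxo-1-(3,4,5-trimethoxyphenyl)propan-2-yl]oxy}phenyl]acrylate | COC(=O)/C=C/c1cc(OCC=C)c(OC(C)C(=O)c2cc(OC)c(OC)c(OC)c2)c(OC)c1 | intermediate
11 | methyl (E)-3-[3-(allyloxy)-4-{[(1S,2S)-1-hydroxy-1-(3,4,5-trimethoxyphenyl)propan-2-yl]oxy}-5-methoxyphenyl]acrylate (threo) | COC(=O)/C=C/c1cc(OCC=C)c(O[C@@H](C)[C@@H](O)c2cc(OC)c(OC)c(OC)c2)c(OC)c1 | intermediate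
12 | methyl (E)-3-[3-hydroxy-4-{[(1S,2S)-1-hydroxy-1-(3,4,5-trimethoxyphenyl)propan-2-yl]oxy}-5-methoxyphenyl]acrylate (threo) | COC(=O)/C=C/c1cc(O)c(O[C@@H](C)[C@@H](O)c2cc(OC)c(OC)c(OC)c2)c(OC)c1 | intermediate
13 | methyl (E)-3-[(2S,3S)-5-methoxy-3-methyl-2-(3,4,5-trimethoxyphenyl)-2,3-dihydro-1,4-benzodioxin-7-yl]acrylate (trans) | COc1cc([C@@H]2Oc3cc(/C=C/C(=O)OC)cc(OC)c3O[C@H]2C)cc(OC)c1OC | intermediate
14 | (E)-3-[(2S,3S)-5-methoxy-3-methyl-2-(3,4,5-trimethoxyphenyl)-2,3-dihydro-1,4-benzodioxin-7-yl]prop-2-en-1-ol | COc1cc([C@@H]2Oc3cc(/C=C/CO)cc(OC)c3O[C@H]2C)cc(OC)c1OC | intermediate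
15 | (E)-3-[(2S,3S)-5-methoxy-3-methyl-2-(3,4,5-trimethoxyphenyl)-2,3-dihydro-1,4-benzodioxin-7-yl]prop-2-enal (CNP0258373.1) | COc1cc([C@@H]2Oc3cc(/C=C/C=O)cc(OC)c3O[C@H]2C)cc(OC)c1OC | target

**Step count**

Total step count: 11. Longest linear sequence: 11 steps (1 to 15); 2, 6 and 9 enter as bought compounds.

**Steps most likely to fail**

Step 7. Racemization of the ketone through its enol may be slower than hydride transfer to the mismatched enantiomer, or the rotamer preference may be too weak. Either erodes the diastereoselectivity, and because the later ring closure is steered by C3 alone, it erodes the enantiomeric purity of the target with it. Fallback (chiral pool in place of the dynamic resolution, from 6 back to 11): Mitsunobu etherification of 6 at its more acidic 4-OH with (R)-2-hydroxy-N-methoxy-N-methylpropanamide (PPh3, diisopropyl azodicarboxylate, THF; inversion) would give (2S)-2-(4-formyl-2-hydroxy-6-methoxyphenoxy)-N-methoxy-N-methylpropanamide F1. Allylation as in step 5 would give (2S)-2-[2-(allyloxy)-4-formyl-6-methoxyphenoxy]-N-methoxy-N-methylpropanamide F2, and Wittig olefination with 9 would give methyl (E)-3-[3-(allyloxy)-5-methoxy-4-{[(2S)-1-[methoxy(methyl)amino]-1-oxopropan-2-yl]oxy}phenyl]acrylate F3. 3,4,5-Trimethoxyphenylmagnesium bromide in THF at −40 °C should add to the N-methoxy-N-methylamide faster than to the conjugated ester and, after work-up of the chelated adduct, release the single enantiomer methyl (E)-3-[3-(allyloxy)-5-methoxy-4-{[(2S)-1-oxo-1-(3,4,5-trimethoxyphenyl)propan-2-yl]oxy}phenyl]acrylate F4. This would be reduced at once with the catalyst of step 7 in the acidic 5:2 formic acid/triethylamine mixture, where the α-centre is not equilibrated and only the carbonyl face (matched pair) has to be controlled, to rejoin the route at 11.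

Step 9. The benzylic cation may lose the C3 proton to give an enol ether (loss of the C3 configuration and, after hydrolysis, cleavage of the aryl ether), or the phenol may capture it with incomplete trans selectivity. Fallback (two SN2 inversions in place of ionization, from 11 back to 13): Mitsunobu esterification of 11 with 4-nitrobenzoic acid (PPh3, diisopropyl azodicarboxylate, THF, 0 °C) would invert the carbinol centre and give the erythro ester methyl (E)-3-[3-(allyloxy)-5-methoxy-4-{[(1R,2S)-1-(4-nitrobenzoyloxy)-1-(3,4,5-trimethoxyphenyl)propan-2-yl]oxy}phenyl]acrylate F5. Methanolysis (K2CO3, MeOH) would give methyl (E)-3-[3-(allyloxy)-4-{[(1R,2S)-1-hydroxy-1-(3,4,5-trimethoxyphenyl)propan-2-yl]oxy}-5-methoxyphenyl]acrylate F6, and deallylation as in step 8 would give methyl (E)-3-[3-hydroxy-4-{[(1R,2S)-1-hydroxy-1-(3,4,5-trimethoxyphenyl)propan-2-yl]oxy}-5-methoxyphenyl]acrylate F7. Intramolecular Mitsunobu etherification (PPh3, diisopropyl azodicarboxylate, THF) would then close the C2–O1 bond by a second inversion at the benzylic carbon (6-exo-tet) and give 13 stereospecifically.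

Step 4. The hindered 4-phenoxide may react slowly with the secondary bromide, so that alkylation at the 3-OH, double alkylation and base-induced loss of HBr from 5 compete. Fallback (a phenol with a single hydroxyl group and ring closure at the aryl carbon, from 5 back to 13): 3-bromo-4-hydroxy-5-methoxybenzaldehyde (5-bromovanillin), in which the bromine atom marks the place of O1, would be alkylated with 5 (K2CO3, DMF) to rac-3-bromo-5-methoxy-4-{[1-oxo-1-(3,4,5-trimethoxyphenyl)propan-2-yl]oxy}benzaldehyde F8. Wittig olefination with 9 would give rac-methyl (E)-3-[3-bromo-5-methoxy-4-{[1-oxo-1-(3,4,5-trimethoxyphenyl)propan-2-yl]oxy}phenyl]acrylate F9, and the reduction of step 7 would give methyl (E)-3-[3-bromo-4-{[(1S,2S)-1-hydroxy-1-(3,4,5-trimethoxyphenyl)propan-2-yl]oxy}-5-methoxyphenyl]acrylate F10. An Ullmann-type intramolecular O-arylation (CuI, 1,10-phenanthroline, Cs2CO3, toluene, 110 °C) would then form the aryl C–O1 bond with both stereocentres untouched and give 13, so that the allylation, the deallylation and the cation are all avoided.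

**Further compounds**

F1 | step 7 | (2S)-2-(4-formyl-2-hydroxy-6-methoxyphenoxy)-N-methoxy-N-methylpropanamide | C[C@H](Oc1c(O)cc(C=O)cc1OC)C(=O)N(C)OC
F2 | step 7 | (2S)-2-[2-(allyloxy)-4-formyl-6-methoxyphenoxy]-N-methoxy-N-methylpropanamide | C[C@H](Oc1c(OCC=C)cc(C=O)cc1OC)C(=O)N(C)OC
F3 | step 7 | methyl (E)-3-[3-(allyloxy)-5-methoxy-4-{[(2S)-1-[methoxy(methyl)amino]-1-oxopropan-2-yl]oxy}phenyl]acrylate | C[C@H](Oc1c(OCC=C)cc(/C=C/C(=O)OC)cc1OC)C(=O)N(C)OC
F4 | step 7 | methyl (E)-3-[3-(allyloxy)-5-methoxy-4-{[(2S)-1-oxo-1-(3,4,5-trimethoxyphenyl)propan-2-yl]oxy}phenyl]acrylate | C[C@H](Oc1c(OCC=C)cc(/C=C/C(=O)OC)cc1OC)C(=O)c1cc(OC)c(OC)c(OC)c1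
F5 | step 9 | methyl (E)-3-[3-(allyloxy)-5-methoxy-4-{[(1R,2S)-1-(4-nitrobenzoyloxy)-1-(3,4,5-trimethoxyphenyl)propan-2-yl]oxy}phenyl]acrylate | COC(=O)/C=C/c1cc(OCC=C)c(O[C@@H](C)[C@H](OC(=O)c2ccc(cc2)[N+](=O)[O-])c2cc(OC)c(OC)c(OC)c2)c(OC)c1
F6 | step 9 | methyl (E)-3-[3-(allyloxy)-4-{[(1R,2S)-1-hydroxy-1-(3,4,5-trimethoxyphenyl)propan-2-yl]oxy}-5-methoxyphenyl]acrylate (erythro) | COC(=O)/C=C/c1cc(OCC=C)c(O[C@@H](C)[C@H](O)c2cc(OC)c(OC)c(OC)c2)c(OC)c1
F7 | step 9 | methyl (E)-3-[3-hydroxy-4-{[(1R,2S)-1-hydroxy-1-(3,4,5-trimethoxyphenyl)propan-2-yl]oxy}-5-methoxyphenyl]acrylate (erythro) | COC(=O)/C=C/c1cc(O)c(O[C@@H](C)[C@H](O)c2cc(OC)c(OC)c(OC)c2)c(OC)c1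
F8 | step 4 | rac-3-bromo-5-methoxy-4-{[1-oxo-1-(3,4,5-trimethoxyphenyl)propan-2-yl]oxy}benzaldehyde | COc1cc(C=O)cc(Br)c1OC(C)C(=O)c1cc(OC)c(OC)c(OC)c1
F9 | step 4 | rac-methyl (E)-3-[3-bromo-5-methoxy-4-{[1-oxo-1-(3,4,5-trimethoxyphenyl)propan-2-yl]oxy}phenyl]acrylate | COC(=O)/C=C/c1cc(Br)c(OC(C)C(=O)c2cc(OC)c(OC)c(OC)c2)c(OC)c1
F10 | step 4 | methyl (E)-3-[3-bromo-4-{[(1S,2S)-1-hydroxy-1-(3,4,5-trimethoxyphenyl)propan-2-yl]oxy}-5-methoxyphenyl]acrylate (threo) | COC(=O)/C=C/c1cc(Br)c(O[C@@H](C)[C@@H](O)c2cc(OC)c(OC)c(OC)c2)c(OC)c1
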